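**Retrosynthetic overview**
1. The ring is numbered O1, C2 (CH3), C3 (CH2OH), C4 (CH2CO2R), C5 (CO2Me), C6. The plan rests on C4: it is β to the side-chain ester carbonyl and bonded to C5, the central carbon of the formyl-ester unit C6H=C5–CO2Me. C4–C5 is therefore the bond an α,β-unsaturated acyl azolium forms with a 1,3-dicarbonyl compound.
2. Target 18 ⇐ desilylation of 17 ⇐ O1–C6 cyclodehydration of the C2 hydroxyl onto the C6 formyl enol of 14 (dihydropyran ring, formed second).
3. 14 ⇐ acyl transfer from the enol lactone 10 (a 3,4-dihydropyran-2-one, formed first and opened again) to catechol-silylated hydroxytyrosol 13.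
4. 10 ⇐ oxidative carbene-catalysed annulation of enal 7 with methyl 3-oxopropanoate 9 (C4–C5 bond, lactone C–O bond, C4 stereocentre).
5. 7 ⇐ methyl (R)-3-hydroxybutanoate 1 (C2 from the chiral pool) by anti hydroxymethylation (C3), two silylations, partial reduction and two-carbon Wittig homologation.

Key step: step 7

Assumption: the (5aS,10bR) antipode of the aminoindanol-derived N-mesityl triazolium salt is taken to be the one that delivers 4S; should the first run give 4R, its mirror image is used with nothing else changed.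

Step 1
Reactants: 1 methyl (R)-3-hydroxybutanoate
Product: 3 methyl (2R,3R)-3-hydroxy-2-(hydroxymethyl)butanoate, via dilithium alkoxide enolate 2 (not isolated)
Conditions: LiN(i-Pr)2 (2.2 equiv), THF, −78 to −20 °C; then CH2O (gas, from cracked paraformaldehyde), −78 °C; aq NH4Cl
Reagents that add atoms: formaldehyde, C=O
Why: Fráter–Seebach reaction in its aldol form: the dianion is a rigid six-membered lithium chelate whose C3 methyl group shields one enolate face, so formaldehyde should bond anti to it and set the new centre as 2R (later ring C3).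

Step 2
Reactants: 3 methyl (2R,3R)-3-hydroxy-2-(hydroxymethyl)butanoate
Product: 4 methyl (2R,3R)-2-[(tert-butyldiphenylsilyloxy)methyl]-3-hydroxybutanoate
Conditions: t-BuPh2SiCl (1.05 equiv), imidazole, CH2Cl2, 0 °C
Reagents that add atoms: tert-butyl(chloro)diphenylsilane, CC(C)(C)[Si](Cl)(c1ccccc1)c1ccccc1
Why: Silyl ether formation under Corey conditions, in which the bulky chlorosilane should discriminate the primary from the secondary hydroxyl.

Step 3
Reactants: 4 methyl (2R,3R)-2-[(tert-butyldiphenylsilyloxy)methyl]-3-hydroxybutanoate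
Product: 5 methyl (2R,3R)-2-[(tert-butyldiphenylsilyloxy)methyl]-3-(triethylsilyloxy)butanoate
Conditions: Et3SiCl (1.3 equiv), imidazole, DMAP (cat.), CH2Cl2, 0 °C to rt
Reagents that add atoms: chlorotriethylsilane, CC[Si](Cl)(CC)CC
Why: Standard silylation of the remaining secondary hydroxyl; the triethylsilyl ether is chosen because mild acid removes it while sparing the other silyl groups.

Step 4
Reactants: 5 methyl (2R,3R)-2-[(tert-butyldiphenylsilyloxy)methyl]-3-(triethylsilyloxy)butanoate
Product: 6 (2R,3R)-2-[(tert-butyldiphenylsilyloxy)methyl]-3-(triethylsilyloxy)butanal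
Conditions: i-Bu2AlH (1.1 equiv), CH2Cl2, −78 °C; MeOH quench at −78 °C; aq KNaC4H4O6 (potassium sodium tartrate)
Reagents that add atoms: none
Why: Partial ester reduction with i-Bu2AlH at −78 °C, where the tetrahedral aluminium hemiacetal, stabilised by the β-silyloxy oxygens, should persist until the cold quench; the α centre is not touched and the aldehyde is used crude.

Step 5
Reactants: 6 (2R,3R)-2-[(tert-butyldiphenylsilyloxy)methyl]-3-(triethylsilyloxy)butanal
Product: 7 (2E,4R,5R)-4-[(tert-butyldiphenylsilyloxy)methyl]-5-(triethylsilyloxy)hex-2-enal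
Conditions: Ph3P=CHCHO (1.3 equiv), toluene, 80 °C
Reagents that add atoms: (triphenylphosphoranylidene)acetaldehyde, O=CC=P(c1ccccc1)(c1ccccc1)c1ccccc1
Why: Wittig olefination with the stabilised formylmethylene ylide, which should give the (E)-enal and is a weak enough base to leave the α-branched aldehyde configurationally intact.

Step 6
Reactants: 8 methyl 3,3-dimethoxypropanoate
Product: 9 methyl 3-oxopropanoate (methyl formylacetate, aldehyde and enol tautomers)
Conditions: 1 M aq HCl, THF, rt; extraction into CH2Cl2, dried cold solution used at once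
Reagents that add atoms: water, O
Why: Acid-catalysed acetal hydrolysis; the methyl ester is inert to dilute acid at room temperature, and the self-condensing formyl ester is kept in cold solution and consumed immediately.

Step 7
Reactants: 7 (2E,4R,5R)-4-[(tert-butyldiphenylsilyloxy)methyl]-5-(triethylsilyloxy)hex-2-enal; 9 methyl 3-oxopropanoate (1.5 equiv)
Product: 10 methyl (4S)-4-[(2R,3R)-1-(tert-butyldiphenylsilyloxy)-3-(triethylsilyloxy)butan-2-yl]-2-oxo-3,4-dihydro-2H-pyran-5-carboxylate
Conditions: (5aS,10bR)-2-mesityl-5a,10b-dihydro-4H,6H-indeno[2,1-b][1,2,4]triazolo[4,3-d][1,4]oxazin-2-ium chloride (10 mol %), 3,3',5,5'-tetra-tert-butyldiphenoquinone (1.2 equiv), i-Pr2NEt (0.3 equiv), 4 Å MS, THF, 0 °C to rt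
Reagents that add atoms: none
Why: The carbene adds to the aldehyde of 7 and the Breslow intermediate is oxidised by the diphenoquinone to the α,β-unsaturated acyl azolium; the enol(ate) of 9 then bonds through its central carbon to the β carbon (C4–C5, by direct conjugate addition or by O-acylation and [3,3] shift), and after proton transfer the formyl enol oxygen attacks the acyl azolium carbonyl and releases the carbene. The closest known reaction is the oxidative carbene-catalysed annulation of enals with β-keto esters and 1,3-diketones to 3,4-dihydropyran-2-ones; a β-formyl ester and a γ-branched aliphatic enal stretch its usual scope. The lactone ring closes by 6-exo-trig O-acylation. The new centre C4 is controlled by the chiral triazolium, whose indane wall leaves one face of the acyl azolium open, while the substrate bias should be small because both γ substituents are CH-type carbons. The step needs carbon bonding of the enol, closure through the formyl and not the ester oxygen, and retention of C3: the first two follow because only the aldehyde enol can give a six-membered enol lactone, the third is served by the substoichiometric hindered amine base and low temperature, which disfavour γ-deprotonation.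

Step 8
Reactants: 11 hydroxytyrosol
Product: 12 tert-butyl{2-[3,4-bis(tert-butyldimethylsilyloxy)phenyl]ethoxy}dimethylsilane
Conditions: t-BuMe2SiCl (3.5 equiv), imidazole, DMF, rt
Reagents that add atoms: tert-butyl(chloro)dimethylsilane, CC(C)(C)[Si](C)(C)Cl
Why: Exhaustive silylation of the two phenols and the primary alcohol under Corey conditions.

Step 9
Reactants: 12 tert-butyl{2-[3,4-bis(tert-butyldimethylsilyloxy)phenyl]ethoxy}dimethylsilane
Product: 13 2-[3,4-bis(tert-butyldimethylsilyloxy)phenyl]ethanol
Conditions: camphorsulfonic acid (0.1 equiv), MeOH/CH2Cl2 (1:1), 0 °C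
Reagents that add atoms: none
Why: Acid-catalysed methanolysis cleaves a primary alkyl silyl ether much faster than aryl silyl ethers, so only the aliphatic oxygen should be unmasked.

Step 10
Reactants: 10 methyl (4S)-4-[(2R,3R)-1-(tert-butyldiphenylsilyloxy)-3-(triethylsilyloxy)butan-2-yl]-2-oxo-3,4-dihydro-2H-pyran-5-carboxylate; 13 2-[3,4-bis(tert-butyldimethylsilyloxy)phenyl]ethanol (1.1 equiv)
Product: 14 2-[3,4-bis(tert-butyldimethylsilyloxy)phenyl]ethyl methyl (2Z,3S)-3-[(2R,3R)-1-(tert-butyldiphenylsilyloxy)-3-(triethylsilyloxy)butan-2-yl]-2-(hydroxymethylidene)pentanedioate (methyl ester at C1, arylethyl ester at C5; enol tautomer of the C6 formyl ester)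
Conditions: DMAP (0.2 equiv), CH2Cl2, 0 °C to rt
Reagents that add atoms: none
Why: DMAP-catalysed acyl transfer from an activated enol ester: the leaving group is the stabilised formyl-ester enolate, so the primary alcohol should open the lactone to the phenethyl ester without touching the methyl ester or C4.

Step 11
Reactants: 14 ring-opened enol ester (name as in step 10)
Product: 17 methyl (2R,3R,4S)-4-(2-{2-[3,4-bis(tert-butyldimethylsilyloxy)phenyl]ethoxy}-2-oxoethyl)-3-[(tert-butyldiphenylsilyloxy)methyl]-2-methyl-3,4-dihydro-2H-pyran-5-carboxylate, via hydroxy enol 15 (not isolated), via lactol 16 (not isolated)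
Conditions: PPTS (0.3 equiv), MeOH/CH2Cl2 (1:4), 0 °C to rt; then solvent exchange to toluene, PPTS, 4 Å MS, 45 °C
Reagents that add atoms: none
Why: Acid-catalysed methanolysis should remove the secondary triethylsilyl ether far faster than the primary tert-butyldiphenylsilyl and aryl silyl ethers; the freed C2 hydroxyl then adds to the C6 formyl carbon (six-membered hemiacetal) and dehydration gives the conjugated β-alkoxyacrylate, an intramolecular vinylogous esterification that makes C5 trigonal and leaves C2, C3 and C4 unchanged.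

Step 12
Reactants: 17 silyl-protected dihydropyran (name as in step 11)
Product: 18 methyl (2R,3R,4S)-4-{2-[2-(3,4-dihydroxyphenyl)ethoxy]-2-oxoethyl}-3-(hydroxymethyl)-2-methyl-3,4-dihydro-2H-pyran-5-carboxylate
Conditions: Bu4NF/AcOH (1:1, 4 equiv), THF, 0 °C to rt, argon
Reagents that add atoms: none
Why: Fluoride-mediated desilylation buffered with acetic acid: the aryl silyl ethers should fall first and the primary tert-butyldiphenylsilyl ether more slowly, while the buffer keeps the catechol protonated and holds back alkoxide-driven δ-lactonisation of the freed hydroxymethyl group onto the neighbouring phenethyl ester.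

**Compound list**
1 | methyl (R)-3-hydroxybutanoate | C[C@@H](O)CC(=O)OC | starting material
2 | dilithium alkoxide enolate of 1 (chelated, enolate oxygen cis to C3) | C[C@@H]([O-])/C=C(\[O-])OC.[Li+].[Li+] | intermediate
3 | methyl (2R,3R)-3-hydroxy-2-(hydroxymethyl)butanoate | COC(=O)[C@H](CO)[C@@H](C)O | intermediate
4 | methyl (2R,3R)-2-[(tert-butyldiphenylsilyloxy)methyl]-3-hydroxybutanoate | COC(=O)[C@H](CO[Si](c1ccccc1)(c1ccccc1)C(C)(C)C)[C@@H](C)O | intermediate
5 | methyl (2R,3R)-2-[(tert-butyldiphenylsilyloxy)methyl]-3-(triethylsilyloxy)butanoate | COC(=O)[C@H](CO[Si](c1ccccc1)(c1ccccc1)C(C)(C)C)[C@@H](C)O[Si](CC)(CC)CC | intermediate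
6 | (2R,3R)-2-[(tert-butyldiphenylsilyloxy)methyl]-3-(triethylsilyloxy)butanal | O=C[C@H](CO[Si](c1ccccc1)(c1ccccc1)C(C)(C)C)[C@@H](C)O[Si](CC)(CC)CC | intermediate
7 | (2E,4R,5R)-4-[(tert-butyldiphenylsilyloxy)methyl]-5-(triethylsilyloxy)hex-2-enal | O=C/C=C/[C@H](CO[Si](c1ccccc1)(c1ccccc1)C(C)(C)C)[C@@H](C)O[Si](CC)(CC)CC | intermediate
8 | methyl 3,3-dimethoxypropanoate | COC(=O)CC(OC)OC | starting material
9 | methyl 3-oxopropanoate (aldehyde tautomer drawn) | COC(=O)CC=O | intermediate
10 | methyl (4S)-4-[(2R,3R)-1-(tert-butyldiphenylsilyloxy)-3-(triethylsilyloxy)butan-2-yl]-2-oxo-3,4-dihydro-2H-pyran-5-carboxylate | COC(=O)C1=COC(=O)C[C@H]1[C@H](CO[Si](c1ccccc1)(c1ccccc1)C(C)(C)C)[C@@H](C)O[Si](CC)(CC)CC | intermediate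
11 | hydroxytyrosol, 4-(2-hydroxyethyl)benzene-1,2-diol | OCCc1ccc(O)c(O)c1 | starting material
12 | tert-butyl{2-[3,4-bis(tert-butyldimethylsilyloxy)phenyl]ethoxy}dimethylsilane | CC(C)(C)[Si](C)(C)OCCc1ccc(O[Si](C)(C)C(C)(C)C)c(O[Si](C)(C)C(C)(C)C)c1 | intermediate
13 | 2-[3,4-bis(tert-butyldimethylsilyloxy)phenyl]ethanol | OCCc1ccc(O[Si](C)(C)C(C)(C)C)c(O[Si](C)(C)C(C)(C)C)c1 | intermediate
14 | 2-[3,4-bis(tert-butyldimethylsilyloxy)phenyl]ethyl methyl (2Z,3S)-3-[(2R,3R)-1-(tert-butyldiphenylsilyloxy)-3-(triethylsilyloxy)butan-2-yl]-2-(hydroxymethylidene)pentanedioate | COC(=O)/C(=C\O)[C@@H](CC(=O)OCCc1ccc(O[Si](C)(C)C(C)(C)C)c(O[Si](C)(C)C(C)(C)C)c1)[C@H](CO[Si](c1ccccc1)(c1ccccc1)C(C)(C)C)[C@@H](C)O[Si](CC)(CC)CC | intermediate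
15 | hydroxy enol: compound 14 with the triethylsilyl group replaced by H (free C2 hydroxyl) | COC(=O)/C(=C\O)[C@@H](CC(=O)OCCc1ccc(O[Si](C)(C)C(C)(C)C)c(O[Si](C)(C)C(C)(C)C)c1)[C@H](CO[Si](c1ccccc1)(c1ccccc1)C(C)(C)C)[C@@H](C)O | intermediate
16 | lactol: C6 hemiacetal of 15 (tetrahydropyran with 6-OH and 5-CO2Me, C5 and C6 as epimer mixtures; C2, C3, C4 as in 17) | COC(=O)C1C(O)O[C@H](C)[C@@H](CO[Si](c2ccccc2)(c2ccccc2)C(C)(C)C)[C@@H]1CC(=O)OCCc1ccc(O[Si](C)(C)C(C)(C)C)c(O[Si](C)(C)C(C)(C)C)c1 | intermediate
17 | methyl (2R,3R,4S)-4-(2-{2-[3,4-bis(tert-butyldimethylsilyloxy)phenyl]ethoxy}-2-oxoethyl)-3-[(tert-butyldiphenylsilyloxy)methyl]-2-methyl-3,4-dihydro-2H-pyran-5-carboxylate | COC(=O)C1=CO[C@H](C)[C@@H](CO[Si](c2ccccc2)(c2ccccc2)C(C)(C)C)[C@@H]1CC(=O)OCCc1ccc(O[Si](C)(C)C(C)(C)C)c(O[Si](C)(C)C(C)(C)C)c1 | intermediate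
18 | methyl (2R,3R,4S)-4-{2-[2-(3,4-dihydroxyphenyl)ethoxy]-2-oxoethyl}-3-(hydroxymethyl)-2-methyl-3,4-dihydro-2H-pyran-5-carboxylate | COC(=O)C1=CO[C@H](C)[C@@H](CO)[C@@H]1CC(=O)OCCc1ccc(O)c(O)c1 | target

**Step count**
Total: 12 steps. Longest linear sequence: 9 steps (1 to 18 through steps 1, 2, 3, 4, 5, 7, 10, 11, 12).

**Steps most likely to fail**

Step 7. The carbene may be diverted onto the formyl group of the nucleophile, or the formyl ester may be lost to self-condensation before it reacts. γ-Deprotonation of the acyl azolium may erode C3, and the facial preference at C4 may be low on the γ-branched enal. The fallback leaves the carbene and oxidant for Lewis-base acyl ammonium catalysis. It sets out from enal 7: Pinnick oxidation (NaClO2, NaH2PO4, 2-methyl-2-butene, t-BuOH/H2O) should give (2E,4R,5R)-4-[(tert-butyldiphenylsilyloxy)methyl]-5-(triethylsilyloxy)hex-2-enoic acid F1. Pivaloyl chloride and i-Pr2NEt in CH2Cl2 at 0 °C convert it into the mixed pivalic anhydride F2. With an isothiourea catalyst (HyperBTM, antipode chosen for 4S), i-Pr2NEt and 9, F2 should undergo the known Michael addition–lactonisation of α,β-unsaturated acyl ammonium ions with 1,3-dicarbonyl compounds, and the route is rejoined at lactone 10.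

Step 11. The acid equilibrium may stall at the hemiacetal or its methyl acetal, or on long acid exposure the freed C2 hydroxyl may lactonise onto the phenethyl or the methyl ester. The fallback separates the two events and drives the dehydration by activation under base. It sets out from 14: AcOH/THF/H2O (3:1:1, rt) removes the triethylsilyl group and the lactol 16 is isolated. MsCl and Et3N in CH2Cl2 at −20 °C convert it into the anomeric methanesulfonate F3, which should lose methanesulfonate by E1cB elimination because C5–H is α to the ester, and the route is rejoined at 17.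

Step 5. Slow olefination of the hindered aldehyde may let epimerisation at its α carbon and β-elimination of silanolate compete, and the product enal may be homologated a second time. The fallback replaces the one-step formyl olefination by an ester olefination and redox adjustment. It sets out from 6: Masamune–Roush Horner–Wadsworth–Emmons reaction (triethyl phosphonoacetate, LiCl, i-Pr2NEt, MeCN, rt) should give ethyl (2E,4R,5R)-4-[(tert-butyldiphenylsilyloxy)methyl]-5-(triethylsilyloxy)hex-2-enoate F4. i-Bu2AlH (2.2 equiv, CH2Cl2, −78 °C) reduces it to (2E,4R,5R)-4-[(tert-butyldiphenylsilyloxy)methyl]-5-(triethylsilyloxy)hex-2-en-1-ol F5, and MnO2 in CH2Cl2 at rt oxidises the allylic alcohol, so that the route is rejoined at enal 7.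

**Further compounds**
F1 | step 7 | (2E,4R,5R)-4-[(tert-butyldiphenylsilyloxy)methyl]-5-(triethylsilyloxy)hex-2-enoic acid | OC(=O)/C=C/[C@H](CO[Si](c1ccccc1)(c1ccccc1)C(C)(C)C)[C@@H](C)O[Si](CC)(CC)CC
F2 | step 7 | mixed anhydride of F1 with pivalic acid | CC(C)(C)C(=O)OC(=O)/C=C/[C@H](CO[Si](c1ccccc1)(c1ccccc1)C(C)(C)C)[C@@H](C)O[Si](CC)(CC)CC
F3 | step 11 | anomeric (C6) methanesulfonate of lactol 16 | COC(=O)C1C(OS(C)(=O)=O)O[C@H](C)[C@@H](CO[Si](c2ccccc2)(c2ccccc2)C(C)(C)C)[C@@H]1CC(=O)OCCc1ccc(O[Si](C)(C)C(C)(C)C)c(O[Si](C)(C)C(C)(C)C)c1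
F4 | step 5 | ethyl (2E,4R,5R)-4-[(tert-butyldiphenylsilyloxy)methyl]-5-(triethylsilyloxy)hex-2-enoate | CCOC(=O)/C=C/[C@H](CO[Si](c1ccccc1)(c1ccccc1)C(C)(C)C)[C@@H](C)O[Si](CC)(CC)CC
F5 | step 5 | (2E,4R,5R)-4-[(tert-butyldiphenylsilyloxy)methyl]-5-(triethylsilyloxy)hex-2-en-1-ol | OC/C=C/[C@H](CO[Si](c1ccccc1)(c1ccccc1)C(C)(C)C)[C@@H](C)O[Si](CC)(CC)CC
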